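**Retrosynthetic overview**
1. Ciwujiatone ← desilylation ← single addition of a 4-silyloxy-3,5-dimethoxyphenyllithium to a cis-fused 6-aryl-3,7-dioxabicyclo[3.3.0]octan-2-one. The lactone C=O becomes the ketone and the lactone O–CH2 becomes the hydroxymethyl group, so their cis relation is carried by the ring fusion.
2. Oxolane ring ← (3+2) annulation of formaldehyde with an endo-6-aryl-3-oxabicyclo[3.1.0]hexan-2-one. The ring O–C(aryl) bond and the CH2–C(alpha to C=O) bond form together.
3. Enabling feature: in the oxolane, the carbon bearing the para-oxygenated 3,5-dimethoxyphenyl ring (donor) and the carbon alpha to the carbonyl (acceptor) are 1,3-related through the CH2OH-bearing carbon, and the O–CH2 unit between them is one formaldehyde. This is a latent donor–acceptor cyclopropane, tied as a γ-lactone through the cis CH2OH/C=O pair.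
4. Cyclopropane lactone ← enantioselective intramolecular cyclopropanation of a (Z)-allylic diazoacetate (sets the one independent stereocentre) ← Sonogashira coupling and semi-hydrogenation. One aryl bromide supplies both aryl rings.
5. Ring order: γ-lactone and cyclopropane together (step 6), oxolane (step 7, cyclopropane consumed), lactone opened (step 8).

Key step: step 7

Abbreviation: TBS = tert-butyldimethylsilyl.
Remark: formaldehyde is charged as paraformaldehyde and written as the monomer; the (5R) catalyst enantiomer is assumed to give the (1S,5R,6S) lactone, by analogy with the sense of induction known for allylic diazoacetates (otherwise the 5S catalyst is used).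

Step 1
Reactants: 1 4-bromo-2,6-dimethoxyphenol
Product: 2 (4-bromo-2,6-dimethoxyphenoxy)(tert-butyl)dimethylsilane
Conditions: TBSCl, imidazole, DMF, 23 °C
Reagents that add atoms: tert-butyldimethylsilyl chloride, CC(C)(C)[Si](C)(C)Cl
Why: Silyl ether protection of the phenol masks the acidic OH for the organometallic, carbene and Lewis acid steps; no stereocentre is formed.

Step 2
Reactants: 2 (4-bromo-2,6-dimethoxyphenoxy)(tert-butyl)dimethylsilane; 3 prop-2-yn-1-ol
Product: 4 3-[4-(TBS-oxy)-3,5-dimethoxyphenyl]prop-2-yn-1-ol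
Conditions: Pd(PPh3)2Cl2 (3 mol %), CuI (6 mol %), i-Pr2NH, THF, 65 °C
Reagents that add atoms: none
Why: Sonogashira coupling of the aryl bromide with the terminal alkyne installs the three-carbon chain, with mild heating to compensate for the electron-rich bromide.

Step 3
Reactants: 4 3-[4-(TBS-oxy)-3,5-dimethoxyphenyl]prop-2-yn-1-ol
Product: 5 (Z)-3-[4-(TBS-oxy)-3,5-dimethoxyphenyl]prop-2-en-1-ol
Conditions: H2 (1 atm), Pd/CaCO3 poisoned with Pb(OAc)2 (Lindlar catalyst), quinoline, EtOAc, 23 °C
Reagents that add atoms: none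
Why: Lindlar semi-hydrogenation adds H2 syn to the alkyne and should give the (Z)-alkene, whose geometry later becomes the endo-aryl (all-cis) arrangement of the cyclopropane.

Step 4
Reactants: 5 (Z)-3-[4-(TBS-oxy)-3,5-dimethoxyphenyl]prop-2-en-1-ol
Product: 6 (Z)-3-[4-(TBS-oxy)-3,5-dimethoxyphenyl]prop-2-en-1-yl bromoacetate
Conditions: BrCH2COBr, NaHCO3, MeCN, 0 °C
Reagents that add atoms: bromoacetyl bromide, BrCC(Br)=O
Why: O-acylation (esterification) of the primary allylic alcohol with the acid bromide under mild bicarbonate buffering gives the bromoacetate needed for diazo formation.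

Step 5
Reactants: 6 (Z)-3-[4-(TBS-oxy)-3,5-dimethoxyphenyl]prop-2-en-1-yl bromoacetate
Product: 7 (Z)-3-[4-(TBS-oxy)-3,5-dimethoxyphenyl]prop-2-en-1-yl diazoacetate
Conditions: TsNHNHTs, DBU, THF, 0 °C
Reagents that add atoms: N,N'-ditosylhydrazine, Cc1ccc(cc1)S(=O)(=O)NNS(=O)(=O)c1ccc(C)cc1
Why: Diazoacetate synthesis by N-alkylation of the bis-sulfonylhydrazine with the bromoacetate and base-induced loss of two sulfinates, under conditions that leave the (Z)-alkene untouched.

Step 6
Reactants: 7 (Z)-3-[4-(TBS-oxy)-3,5-dimethoxyphenyl]prop-2-en-1-yl diazoacetate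
Product: 8 (1S,5R,6S)-6-[4-(TBS-oxy)-3,5-dimethoxyphenyl]-3-oxabicyclo[3.1.0]hexan-2-one (aryl endo, cis to C2 and C4)
Conditions: Rh2(5R-MEPY)4 (1 mol %; MEPY = methyl 2-oxopyrrolidine-5-carboxylate), CH2Cl2, reflux, slow addition of 7
Reagents that add atoms: none
Why: Intramolecular cyclopropanation by a chiral dirhodium carboxamidate carbene adds stereospecifically to the (Z)-alkene, so the aryl group ends up endo, while the catalyst selects the alkene face and thereby sets C5 (and with it C1 and C6) with the high enantioselectivity expected for this class of allylic diazoacetates.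

Step 7
Reactants: 8 (1S,5R,6S)-6-[4-(TBS-oxy)-3,5-dimethoxyphenyl]-3-oxabicyclo[3.1.0]hexan-2-one; 9 formaldehyde
Product: 10 (1R,5R,6S)-6-[4-(TBS-oxy)-3,5-dimethoxyphenyl]-3,7-dioxabicyclo[3.3.0]octan-2-one (cis-fused, aryl exo, trans to C4)
Conditions: (CH2O)n (5 equiv), Sc(OTf)3 (20 mol %), 4 Å MS, ClCH2CH2Cl, 0 to 40 °C
Reagents that add atoms: none
Why: Proposed new method: Sc(OTf)3 binds the lactone carbonyl, whose π* orbital is held by the five-membered ring in overlap with the exocyclic cyclopropane bond C1–C6, while the 4-silyloxy-3,5-dimethoxyphenyl ring on C6 polarises the same bond, so that the oxygen of formaldehyde opens C1–C6 at C6 with inversion (SN2-like, or through a tight benzylic ion pair) and the O-alkylated oxocarbenium ion so formed is captured at its CH2 carbon by the scandium lactone enolate at C1. The closest known reaction type is the Lewis acid-catalysed (3+2) annulation of 2-arylcyclopropane-1,1-diesters with aldehydes, which is stereospecific with inversion at the donor carbon, together with the Lewis acid annulations of 2-alkoxycyclopropane monoesters with carbonyl compounds; the extension proposed is to a lactone-fused cyclopropane with a single acceptor and an aryl donor, reasoned to be feasible because of the enforced orbital alignment, the strain of the all-cis bicycle and the absence of an acidic proton that could quench the enolate (the phenol stays silylated). The oxolane ring is closed by a 5-(enolexo)-endo-trig aldol-type attack of the enolate on the oxocarbenium carbon. C5 is untouched, C6 is set by inversion so that the endo aryl of 8 becomes exo in 10, an outcome that an ionised pathway should also give because the convex-face arrangement is the less hindered and more stable one, and C1 is set by the ring fusion, since only the cis-fused bicyclo[3.3.0] lactone can form. The step needs regioselective cleavage of C1–C6 over C1–C5, secured by the donor aryl sitting only on C6, and chemoselectivity for annulation over Friedel–Crafts hydroxymethylation of the electron-rich ring and over isomerisation to the benzylidene lactone, addressed by a chloride-free triflate Lewis acid, excess formaldehyde and the lowest workable temperature.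

Step 8
Reactants: 10 (1R,5R,6S)-6-[4-(TBS-oxy)-3,5-dimethoxyphenyl]-3,7-dioxabicyclo[3.3.0]octan-2-one; 2 (4-bromo-2,6-dimethoxyphenoxy)(tert-butyl)dimethylsilane
Product: 13 [(3R,4R,5S)-5-[4-(TBS-oxy)-3,5-dimethoxyphenyl]-4-(hydroxymethyl)oxolan-3-yl][4-(TBS-oxy)-3,5-dimethoxyphenyl]methanone, via aryllithium 11 (not isolated), via lithium hemiketal alkoxide 12 (not isolated)
Conditions: 2, n-BuLi, THF, −78 °C; then 10, −78 °C; aq NH4Cl at −78 °C
Reagents that add atoms: none
Why: Halogen–lithium exchange gives 11, which should add only once to the lactone carbonyl (organolithium addition to a lactone) because the bicyclic alkoxide 12 does not collapse at −78 °C, and protonation on quench opens 12 to the hydroxy ketone with the acyl and hydroxymethyl groups cis as in the ring fusion, no stereocentre being touched.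

Step 9
Reactants: 13 [(3R,4R,5S)-5-[4-(TBS-oxy)-3,5-dimethoxyphenyl]-4-(hydroxymethyl)oxolan-3-yl][4-(TBS-oxy)-3,5-dimethoxyphenyl]methanone
Product: 14 ciwujiatone, [(3R,4R,5S)-5-(4-hydroxy-3,5-dimethoxyphenyl)-4-(hydroxymethyl)oxolan-3-yl](4-hydroxy-3,5-dimethoxyphenyl)methanone
Conditions: Bu4NF, AcOH (1:1), THF, 0 °C
Reagents that add atoms: none
Why: Fluoride desilylation of the two aryl silyl ethers, buffered with AcOH so that the phenoxides are protonated at once and the epimerisable ketone α-carbon and the β-alkoxy ketone are not exposed to base.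

**Compound list**
1 | 4-bromo-2,6-dimethoxyphenol | COc1cc(Br)cc(OC)c1O | starting material
2 | (4-bromo-2,6-dimethoxyphenoxy)(tert-butyl)dimethylsilane | COc1cc(Br)cc(OC)c1O[Si](C)(C)C(C)(C)C | intermediate
3 | prop-2-yn-1-ol | OCC#C | starting material
4 | 3-[4-(TBS-oxy)-3,5-dimethoxyphenyl]prop-2-yn-1-ol | COc1cc(C#CCO)cc(OC)c1O[Si](C)(C)C(C)(C)C | intermediate
5 | (Z)-3-[4-(TBS-oxy)-3,5-dimethoxyphenyl]prop-2-en-1-ol | COc1cc(/C=C\CO)cc(OC)c1O[Si](C)(C)C(C)(C)C | intermediate
6 | (Z)-3-[4-(TBS-oxy)-3,5-dimethoxyphenyl]prop-2-en-1-yl bromoacetate | COc1cc(/C=C\COC(=O)CBr)cc(OC)c1O[Si](C)(C)C(C)(C)C | intermediate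
7 | (Z)-3-[4-(TBS-oxy)-3,5-dimethoxyphenyl]prop-2-en-1-yl diazoacetate | COc1cc(/C=C\COC(=O)C=[N+]=[N-])cc(OC)c1O[Si](C)(C)C(C)(C)C | intermediate
8 | (1S,5R,6S)-6-[4-(TBS-oxy)-3,5-dimethoxyphenyl]-3-oxabicyclo[3.1.0]hexan-2-one (aryl endo) | O=C1OC[C@H]2[C@@H]1[C@H]2c3cc(OC)c(O[Si](C)(C)C(C)(C)C)c(OC)c3 | intermediate
9 | formaldehyde (charged as paraformaldehyde) | C=O | starting material
10 | (1R,5R,6S)-6-[4-(TBS-oxy)-3,5-dimethoxyphenyl]-3,7-dioxabicyclo[3.3.0]octan-2-one (cis-fused, aryl exo) | O=C1[C@H]2CO[C@H](c3cc(OC)c(O[Si](C)(C)C(C)(C)C)c(OC)c3)[C@H]2CO1 | intermediate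
11 | [4-(TBS-oxy)-3,5-dimethoxyphenyl]lithium | [Li]c1cc(OC)c(O[Si](C)(C)C(C)(C)C)c(OC)c1 | intermediate
12 | lithium alkoxide of the cis-fused 2,6-diaryl-3,7-dioxabicyclo[3.3.0]octan-2-ol (ring stereocentres as in 10, hemiketal carbon not assigned) | [Li]OC1(c2cc(OC)c(O[Si](C)(C)C(C)(C)C)c(OC)c2)[C@H]2CO[C@H](c3cc(OC)c(O[Si](C)(C)C(C)(C)C)c(OC)c3)[C@H]2CO1 | intermediate
13 | [(3R,4R,5S)-5-[4-(TBS-oxy)-3,5-dimethoxyphenyl]-4-(hydroxymethyl)oxolan-3-yl][4-(TBS-oxy)-3,5-dimethoxyphenyl]methanone | COc1cc(C(=O)[C@H]2CO[C@H](c3cc(OC)c(O[Si](C)(C)C(C)(C)C)c(OC)c3)[C@H]2CO)cc(OC)c1O[Si](C)(C)C(C)(C)C | intermediate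
14 | ciwujiatone, [(3R,4R,5S)-5-(4-hydroxy-3,5-dimethoxyphenyl)-4-(hydroxymethyl)oxolan-3-yl](4-hydroxy-3,5-dimethoxyphenyl)methanone | COc1cc(C(=O)[C@H]2CO[C@H](c3cc(OC)c(O)c(OC)c3)[C@H]2CO)cc(OC)c1O | target

**Step count**
Total steps: 9. Longest linear sequence: 9 (steps 1 to 9; bromide 2 is used a second time in step 8).

**Steps most likely to fail**

Step 7 (proposed new method). The single lactone acceptor may not activate the cyclopropane enough, so that Lewis acid-activated formaldehyde attacks the electron-rich arene (Friedel–Crafts hydroxymethylation) or the ring opens with proton loss to a benzylidene lactone before annulation occurs. The fallback uses the established doubly activated version, sets out from 5 and comes back at 10. Alcohol 5 would be acylated with methyl malonyl chloride (pyridine, CH2Cl2, 0 °C) to (Z)-3-[4-(TBS-oxy)-3,5-dimethoxyphenyl]prop-2-en-1-yl methyl malonate F1. Diazo transfer (4-acetamidobenzenesulfonyl azide, Et3N, MeCN) would give the corresponding methyl 2-diazomalonate F2. Copper-catalysed intramolecular cyclopropanation (Cu(MeCN)4PF6 with a chiral bisoxazoline, CH2Cl2, 40 °C), stereospecific for the (Z)-alkene, should give methyl (1S,5R,6R)-6-[4-(TBS-oxy)-3,5-dimethoxyphenyl]-2-oxo-3-oxabicyclo[3.1.0]hexane-1-carboxylate F3. This has the same spatial arrangement as 8 with CO2Me in place of H at C1, and would be brought to enantiopurity by crystallisation or chromatography on a chiral phase if catalyst control is incomplete. The lactone–ester pair is a malonate-type acceptor, so the Lewis acid (3+2) annulation with 9 (Sc(OTf)3, CH2Cl2, 0 °C) falls in the known class and should give, with inversion at the aryl-bearing carbon, methyl (1R,5R,6S)-6-[4-(TBS-oxy)-3,5-dimethoxyphenyl]-2-oxo-3,7-dioxabicyclo[3.3.0]octane-1-carboxylate F4. Krapcho dealkoxycarbonylation (LiCl, wet DMSO, 130 °C) would then deliver 10, since protonation of the lactone enolate can only give the cis-fused bicycle.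

Step 8. The hemiketal alkoxide may collapse early and the ketone take up a second aryllithium (over-addition), or the aryllithium may enolise the lactone instead of adding. The fallback passes through a Weinreb amide, sets out from 10 and comes back at 14. Lactone 10 would be opened with Me(MeO)NH·HCl and AlMe3 (CH2Cl2, 0 °C) to (3R,4R,5S)-5-[4-(TBS-oxy)-3,5-dimethoxyphenyl]-4-(hydroxymethyl)-N-methoxy-N-methyloxolane-3-carboxamide F5. The primary alcohol would be silylated at once (TBSCl, imidazole, DMF) to the TBS ether of this amide F6. Aryllithium 11 (made from 2 and n-BuLi as in step 8; THF, −78 °C) should give, through a chelated tetrahedral adduct that cannot over-add, the tris-silylated ketone F7. Bu4NF/AcOH (THF, 23 °C) would remove all three silyl groups and give 14 directly.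

Step 6. Enantiofacial selection may be incomplete with this bulky, electron-rich aryl alkene, or the carbene may be diverted to dimerisation. The fallback replaces catalyst control by resolution, sets out from 7 and comes back at 8. Cyclopropanation of 7 with Rh2(OAc)4 (CH2Cl2, slow addition) remains stereospecific for the (Z)-alkene and should give the racemic endo-aryl lactone, that is 8 together with its enantiomer (1R,5S,6R)-6-[4-(TBS-oxy)-3,5-dimethoxyphenyl]-3-oxabicyclo[3.1.0]hexan-2-one F8. The enantiomers would be separated by preparative chromatography on a chiral stationary phase, and 8 re-enters the route at step 7.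

**Further compounds**
F1 | step 7 | (Z)-3-[4-(TBS-oxy)-3,5-dimethoxyphenyl]prop-2-en-1-yl methyl malonate | COC(=O)CC(=O)OC/C=C\c1cc(OC)c(O[Si](C)(C)C(C)(C)C)c(OC)c1
F2 | step 7 | (Z)-3-[4-(TBS-oxy)-3,5-dimethoxyphenyl]prop-2-en-1-yl methyl 2-diazomalonate | COC(=O)C(=[N+]=[N-])C(=O)OC/C=C\c1cc(OC)c(O[Si](C)(C)C(C)(C)C)c(OC)c1
F3 | step 7 | methyl (1S,5R,6R)-6-[4-(TBS-oxy)-3,5-dimethoxyphenyl]-2-oxo-3-oxabicyclo[3.1.0]hexane-1-carboxylate | O=C1OC[C@H]2[C@]1(C(=O)OC)[C@H]2c3cc(OC)c(O[Si](C)(C)C(C)(C)C)c(OC)c3
F4 | step 7 | methyl (1R,5R,6S)-6-[4-(TBS-oxy)-3,5-dimethoxyphenyl]-2-oxo-3,7-dioxabicyclo[3.3.0]octane-1-carboxylate | O=C1[C@@]2(C(=O)OC)CO[C@H](c3cc(OC)c(O[Si](C)(C)C(C)(C)C)c(OC)c3)[C@H]2CO1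
F5 | step 8 | (3R,4R,5S)-5-[4-(TBS-oxy)-3,5-dimethoxyphenyl]-4-(hydroxymethyl)-N-methoxy-N-methyloxolane-3-carboxamide | CON(C)C(=O)[C@H]1CO[C@H](c2cc(OC)c(O[Si](C)(C)C(C)(C)C)c(OC)c2)[C@H]1CO
F6 | step 8 | (3R,4R,5S)-5-[4-(TBS-oxy)-3,5-dimethoxyphenyl]-4-[(TBS-oxy)methyl]-N-methoxy-N-methyloxolane-3-carboxamide | CON(C)C(=O)[C@H]1CO[C@H](c2cc(OC)c(O[Si](C)(C)C(C)(C)C)c(OC)c2)[C@H]1CO[Si](C)(C)C(C)(C)C
F7 | step 8 | [(3R,4R,5S)-5-[4-(TBS-oxy)-3,5-dimethoxyphenyl]-4-[(TBS-oxy)methyl]oxolan-3-yl][4-(TBS-oxy)-3,5-dimethoxyphenyl]methanone | COc1cc(C(=O)[C@H]2CO[C@H](c3cc(OC)c(O[Si](C)(C)C(C)(C)C)c(OC)c3)[C@H]2CO[Si](C)(C)C(C)(C)C)cc(OC)c1O[Si](C)(C)C(C)(C)C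
F8 | step 6 | (1R,5S,6R)-6-[4-(TBS-oxy)-3,5-dimethoxyphenyl]-3-oxabicyclo[3.1.0]hexan-2-one (enantiomer of 8) | O=C1OC[C@@H]2[C@H]1[C@@H]2c3cc(OC)c(O[Si](C)(C)C(C)(C)C)c(OC)c3
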